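The question is how much X stands in the flask at 2.5 d, and which option raises it.

- oak: Q 0.071 M; E 0.071 M; the very flask that is asked about, followed so far
- flask: Q 0.071 M; E 0.0710 M; time 2.5 d

- oak (time / h: X / %): 2.00: 58.2; 6.00: 71.8; 10.0: 73.0; 15.0: 74.9; 20.0: 75.2; 30.0: 71.7; 40.0: 74.8

(standard deviation of a reading: 1 percentage point)

- Monday's: change nothing and wait 20 h more
- Sunday's: at 2.5 d add Q, 50.0% of the amount charged, then wait 20 h
- Tuesday's: at 2.5 d add E, 100% of the amount charged, then wait 20 h

- X, in percent of the Q first charged, at 2.5 d
- which option adds most X ("none" when 2 percentage points or less is all one gets) (Monday's / Sunday's / Tuesday's / none)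
- X present, in percent of the Q first charged, after Monday's
- X present, in percent of the Q first charged, after Tuesday's

- additions bring no volume worth counting
- the analysis behind the earlier runs scatters by 1 percentage point, standard deviation
- steps under discussion: Q + E <-> X + L; E -> J; L -> G

1. From 10.0 h on, the readings lie level at a mean of 73.9%, so this reckoning expects that figure at 2.5 d and no gain from Monday's.

2. The readings do not exclude an equilibrium, but this reckoning commits to a stall: the E that did not make X is taken to have gone to J, reckoned at 26.1% of its charge.

3. Both exits are first order in E, so E cancels from their ratio. With the way back neglected, the rate into X over the rate into J equals s times free Q. Here s, the selectivity factor, is the rate constant of linking over that of loss to J.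

4. Free Q falls along the run, so the curve is replaced by a mean. The plain mean of start and end, 0.0448 M, gives s = 63.3 M⁻¹. The exact sum needs the logarithmic mean, (start − end)/ln(start/end), which is 0.0390 M, less than the plain mean. It gives the selectivity factor s = 72.6 M⁻¹, a reading that carries the scatter of the plateau, and the s from the plain mean lies 12.8% below it.

5. In this stall the E charge is reckoned as 73.9% in X and 26.1% in J, which sums to the charge, so Sunday's is expected to gain nothing.

6. On Tuesday's, a reckoned 0.0185 M of free Q meets 0.0710 M of fresh E, more than the Q needs. About 0.0525 M of E then goes to J, so free Q falls by a factor exp(s × that) = 45.2. This reckoning puts X at 99.4%. The wait of 20 h is longer than the 10.0 h the run took to level.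

The forecast gives 74.2% now, 74.2% after Monday's, and Tuesday's as best at 91%, lower than this reckoning, since “its yield is uncertain”.

The flask gives 74.8% at 2.5 d and 74.8% after Monday's. Sunday's gains 0 percentage points, and Tuesday's gains 25 points, reaching 99.4%, which is where the forecast parts from the flask.

    Q + E ⇌ X + L (K = 2.80, k = 12.0 M⁻¹ h⁻¹)
    E → J (k = 0.150 h⁻¹)
    L → G (k = 4.00 h⁻¹)

The neighbour flask holds 0.018 M of E, 0.254 equiv, with Q as charged. Taking mean free Q as the charge less half that E gives 0.0620 M. The ratio of exits is then s times that, 4.50, so 81.8% of the E is reckoned to go into X. That reckons X at 20.7% of the charged Q. The neighbour gives 21.1%, with 79% of its Q still free.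

The readings were generated by integration for an exercise; the scatter is artificial.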